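The numbers were drawn at random within sensible limits; the result is computed.

The amounts on the catalyst side of this flask were small: I had 0.900 mM of catalyst against 18 mM of starting material.

starting material 18 mM; gas phase 3.0 mM (held); catalyst 5 mol%; time 5.0 min

    gas phase ⇌ dissolved gas, rate k1*(csat - [dissolved gas]) (k1 = 0.021 s⁻¹, csat = 3.0 mM)
    starting material + dissolved gas + catalyst → catalyst + product (k2 = 880 L² mol⁻² s⁻¹)
    catalyst + product ⇌ idle complex, settled at all times (K3 = 3500 L mol⁻¹)
    starting material ⇌ dormant form (K4 = 0.33, k4 = 0.028 s⁻¹)

- what is said of product includes idle complex
- at the start none of the gas is dissolved
- run time (flask): 5.0 min

- ash: doubling the transfer coefficient of step 1, all else as stated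
- alder: doubling the saturation concentration of gas phase, all else as stated
- cedar: doubling the amount of catalyst, all else as stated

1. how much product and idle complex together there is at 5.0 min, in percent of the starting material charged
2. the change that raises the amount of product and idle complex together at 5.0 min, in percent of the starting material charged most ("none" if none brings more than 2 percentage points) (ash / alder / cedar / none)
3. amount of product and idle complex together at 5.0 min, in percent of the starting material charged, after cedar

The gas started at zero, so I counted dissolved gas at 3.0 mM and took a lag of 47.6 s off the run. The dormant equilibrium relaxes with a half-life of 0.102 min, shorter than the run, so I held free starting material at 13.5 mM. But product binds catalyst (product inhibition), and I took that fast balance as settled. This gave me the half-binding level P_h = 0.286 mM, the free product concentration P at which half of the catalyst is idle complex; the free share is P_h/(P_h+P).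

I wrote S for what the rate of product formation adds up to over the shortened run when it is held at these two concentrations with all the catalyst counted as free: S = 8.12 mM, a sum for the reckoning and not an amount of product in this flask. Summing the slowing rate over the run gives P plus P squared over twice P_h equal to S. Counting all product as free, I got 10.5 %, and 15.4 % for cedar. Alder doubles S as well, so my reckoning tied the two, while ash raises S by 9.43 %.

The forecast gave 12.6 % (11 % to 14.5 %), cedar as best, and 19.7 % (17.5 % to 22 %), holding that “Product binds the catalyst tightly”. Its yield stood above mine.

The simulation gave 12.1 %, 18.9 % after cedar, and cedar as best, with gains of 0.92 percentage points for ash, 4.9 points for alder and 6.9 points for cedar.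

At 5.00 min the flask held 83.3 % of its catalyst as idle complex, which left 1.42 mM of free product. P_h then gives a free share of 16.8 %, and the flask showed 16.7 %. The neighbouring flask with 1.2 mol% of catalyst has S = 1.95 mM, and the same quadratic gives 4.49 %. That neighbouring flask gave 4.71 %, with 29.1 % of its catalyst free.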